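The easy mistake is to set over-reaction product against the starting material charged. The listed step makes it from target, so I set it against target and ask what fraction of target is left.

| flask | starting material | partner | second substrate | free catalyst | remark | time |
|---|---|---|---|---|---|---|
| eta | 0.10 M | 0.20 M | 0.10 M | 1 mM | run made earlier |  |
| alpha | 0.10 M | 0.20 M | 0.10 M | 0.50 mM | run made earlier |  |
| gamma | 0.10 M | 0.20 M | 0.10 M | 2 mM | run made earlier |  |
| cedar | 0.10 M (in portions, 3, over 3.0 d) | 0.200 M | 0.100 M | 1.0 mM | first portion at the start, last at 3.0 d | 5.0 d |
| alder | 0.10 M | 0.200 M (fed, over 3.0 d) | 0.100 M | 1.0 mM | all else is in the flask from the start; the feed brings no volume worth counting | 5.0 d |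
| elm | 0.10 M (fed, over 3.0 d) | 0.200 M | 0.100 M | 1.0 mM | all else is in the flask from the start; the feed brings no volume worth counting | 5.0 d |
| birch | 0.10 M | 0.200 M | 0.100 M | 1.0 mM | everything together at the start | 5.0 d |

| run | time / d | over-reaction product / % | target / % |
|---|---|---|---|
| eta | 0.625 | 1.7 | 18.8 |
| eta | 1.67 | 3.6 | 18.1 |
| eta | 3.00 | 3.7 | 15.9 |
| eta | 5.00 | 8.3 | 12.8 |
| alpha | 0.417 | 0.1 | 10.9 |
| alpha | 1.04 | 1.2 | 12.1 |
| alpha | 2.08 | 1.9 | 10.8 |
| alpha | 3.00 | 2.1 | 9.4 |
| gamma | 0.250 | 2.4 | 33.9 |
| gamma | 0.500 | 0.9 | 31.2 |
| gamma | 1.25 | 5.4 | 29.0 |
| gamma | 3.00 | 13.4 | 25.2 |

(readings scatter by 1 percentage point)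

- percentages count the starting material that a species holds: one idle adduct counts as two
- target is meant together with its idle adduct
- the numbers in the tables scatter by 1 percentage point (one standard deviation)
- steps thought possible: starting material + partner + free catalyst -> free catalyst + target; second substrate + partner + free catalyst -> free catalyst + second product; free catalyst -> spent catalyst; starting material + target <-> idle adduct; target -> over-reaction product
- in an amount of target, one idle adduct counts as one target

1. the flask that comes out highest in amount of over-reaction product, in percent of the starting material charged; "all alike" if 1.5 percentage points covers them all (cedar / alder / elm / birch / all alike)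
2. amount of over-reaction product at the end, in percent of the starting material charged, cedar
3. amount of over-reaction product at the end, in percent of the starting material charged, alder
4. amount of over-reaction product at the end, in percent of the starting material charged, elm
5. amount of over-reaction product at the end, in percent of the starting material charged, birch

In eta, target plus over-reaction product reads 20.5% at 0.625 d and 21.1% at 5.00 d, equal within the scatter of 1 percentage point. So in eta the burst of target is over by the first reading, and from then on target turns into over-reaction product. At 5.00 d the fraction left in eta reads 60.7%.

Suppose a fixed fraction of c(target) goes each day. Then the fractions left multiply, and one constant tells the fall. The eta readings put it at 0.100 d⁻¹. I call this the drain constant, the share of c(target) lost per day with bound target counted; it is a pseudo-first-order constant.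

Birch repeats eta, so I take the eta reading, 8.3%. In cedar the first portion is a third of the charge. The next portion comes at 1.50 d, later than the first eta reading, so I count the first portion alone. I take the first step as first order in starting material, so I estimate 7.03% of target from that portion. If the drain runs as in eta, it takes 39.3% of that by 5.0 d, and my estimate is 2.77%. For alder and elm I borrow the forecast's target of about 1% and take the same 39.3% of it.

The forecast names birch highest: birch 7.8%, cedar 3%, alder 0.3%, elm 0.4%. Its ground is this: “afterwards target only drains to over-reaction product”.

Birch gives 8.23%, cedar 3.68%, above my 2.77%, alder 0.125% and elm 0.204%, so birch stands highest, as forecast.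

starting material + partner + free catalyst → free catalyst + target (k = 1290 M⁻² h⁻¹); second substrate + partner + free catalyst → free catalyst + second product (k = 452 M⁻² h⁻¹); free catalyst → spent catalyst (k = 0.855 h⁻¹); starting material + target ⇌ idle adduct, settled at all times (K = 174 M⁻¹); target → over-reaction product (k = 0.0487 h⁻¹) In birch at 5.00 d, free target has a half-life of 0.59 d by its own step, while the drain constant gives 6.93 d for target with its bound forms, which is longer. Idle adduct in birch then holds 24.3%. It counts double, so it carries 12.2% of the charge as target, out of the 13.2% of target. Birch left until 12 d has 7.08% of target, and the drain constant gives 6.36%.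

The readings stem from a simulated flask on assumed constants; the scatter is artificial.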